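4.11 mM of X is the number I carry through this flask: the crossover level, the c_X at which the loss to X2 and the passage through Z towards D take X equally fast.

| flask | X | time | remark |
|---|---|---|---|
| Thursday's | 32 mM | 1.5 h | everything together in a closed stirred flask, run for 1.5 h |
| Monday's | 32 mM |  | a single well-mixed tank run continuously and read at steady state, 4.50 h in it on average |
| Saturday's | 32 mM |  | a single well-mixed tank run continuously and read at steady state, 1.5 h in it on average |

- the set-up with the highest amount of D at the outlet or at the end, in percent of the X put in ("none" if the first two lie within 2 percentage points) (Thursday's / Monday's / Saturday's / none)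
- amount of D at the outlet or at the end, in percent of the X put in, Thursday's
- amount of D at the outlet or at the end, in percent of the X put in, Monday's
- amount of D at the outlet or at the end, in percent of the X put in, Saturday's

- a species is counted by the X in it: one X2 counts as two
- a step written with two of one species runs at k times the square of its concentration and takes two of it each time
- the stated concentrations are those of everything mixed, before any reaction; amounts are the same in each set-up
- run time (Thursday's): 1.5 h

    D ⇌ L (K1 = 0.28, k1 = 0.21 min⁻¹)
    Z → D (k2 = 0.20 min⁻¹)
    X ⇌ Q (K3 = 1.7, k3 = 0.069 min⁻¹)
    2 X → X2 (k4 = 1.5 L mol⁻¹ min⁻¹)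
    X ⇌ Z (K5 = 0.083, k5 = 0.048 min⁻¹)

X goes reversibly to Q and to Z, Z goes on to D, D goes reversibly to L, and two X join to X2. Z lives 1.28 min, shorter than the run, so I hold it quasi-steady, and X feeds D+L at first order with 0.01233 min⁻¹. The X2 step, at the charged amount, runs at 0.0960 min⁻¹. The selectivity towards D+L is then the crossover divided by the crossover plus c_X.

For the tanks I take Q at its equilibrium with X and solve the balance of the charge, a quadratic in c_X. Monday's tank gives 3.58 mM, below the crossover, and Saturday's gives 5.92 mM, above it. D's forward half-life of 3.30 min is shorter than the time in the vessel, so D holds 78.1% of D+L. That makes Monday's 29.1% and Saturday's 16.0%. For Thursday's closed flask I drop Q, and X then counts for 19.0 min at full charge, which gives a rough 18.3%. My choice is Monday's.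

The forecast also names Monday's, with 16.5%, 29.3% and 16.6% for Thursday's, Monday's and Saturday's. Its Thursday's figure, from “a coarse hand integration with Q buffering”, stands below mine.

The simulation gives Monday's, with 16.2%, 29.3% and 16.6% in the same order.

Saturday's tank reads 6.20 mM of X, above the crossover, and at that level X2 takes X 1.51 times as fast as the passage through Z does, a selectivity of 39.9% towards D+L. Monday's tank, below the crossover by my reckoning, has a selectivity of 53.4%, and its outlet holds 29.3% of D against 16.6% at Saturday's.

(The constants are made up; the flask was simulated.)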